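## Retrosynthetic overview

1. C1–C14 is closed last: a nickel/chromium-catalysed reductive coupling of a terminal alkyne (C1) with the C14 aldehyde forms the 14-membered ring, the exocyclic methylidene and the 14S carbinol.
2. C7–C8 joins the two halves: an indium-mediated 2-(methoxycarbonyl)allylation of a west α-hydroxy aldehyde (C1–C7) with an east allylic bromide (C8–C14 plus the acrylate carbons), then acid closure of the cis α-methylidene γ-lactone (first ring).
3. The C10–C11 epoxide is made by Shi epoxidation of the E-trisubstituted alkene after the union (second ring); the macrocycle is the third ring.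
4. West fragment: the C4–C5 bond comes from a CuI-catalysed Grignard opening of the Shi epoxide of crotonaldehyde dimethyl acetal, which sets 5S and 6R.
5. East fragment: zirconium-catalysed methylalumination of silylated pent-4-yn-1-ol, oxirane opening, oxidation, vinylalumination with methyl propiolate and SN2' bromination.

Assumption: the ring carbons are numbered C1–C14 in the order they stand in the SMILES string (C1 carries the exocyclic methylidene, C14 the allylic hydroxyl); in this numbering the target is 5S,6R,7R,8S,10R,11R,14S.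

## Route

**West fragment (C1–C7)**

Step 1
Reactants: 1 5-chloropent-1-yne
Product: 3 (5-chloropent-1-yn-1-yl)trimethylsilane, via lithium acetylide 2 (not isolated)
Conditions: n-BuLi, THF, −78 °C; Me3SiCl, −78 → 23 °C
Reagents that add atoms: chlorotrimethylsilane C[Si](C)(C)Cl
Why: The alkyne C–H is lithiated at −78 °C much faster than the primary chloride reacts and the acetylide is C-silylated (lithiation–silylation), which masks the acidic proton so that the chloride can be turned into a Grignard reagent.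

Step 2
Reactants: 4 (E)-1,1-dimethoxybut-2-ene
Product: 5 (2R,3S)-2-(dimethoxymethyl)-3-methyloxirane
Conditions: 1,2:4,5-di-O-isopropylidene-β-L-erythro-2,3-hexodiulo-2,6-pyranose (ent-Shi ketone, 30 mol %), KHSO5 (as the triple salt 2KHSO5·KHSO4·K2SO4), K2CO3, Bu4NHSO4 (cat.), MeCN–(MeO)2CH2–H2O, 0 °C, pH 10.5
Reagents that add atoms: potassium peroxymonosulfate [K+].[O-]S(=O)(=O)OO
Why: Shi asymmetric epoxidation (chiral dioxirane, spiro transition state) of the E-disubstituted alkene gives the trans epoxide, the L-fructose-derived ketone delivers the (2R,3S) isomer that fixes C6 and the face for inversion at C5, and the acetal is stable at this pH.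

Step 3
Reactants: 3 (5-chloropent-1-yn-1-yl)trimethylsilane and 5 (2R,3S)-2-(dimethoxymethyl)-3-methyloxirane
Product: 7 (2R,3S)-1,1-dimethoxy-3-methyl-8-(trimethylsilyl)oct-7-yn-2-ol, via Grignard reagent 6 (not isolated)
Conditions: Mg, I2 (cat.), THF, 50 °C; then CuI (10 mol %), 5, THF, −30 → 0 °C; aq. work-up
Reagents that add atoms: none
Why: Copper-catalysed SN2 opening of the epoxide by the alkyl Grignard reagent takes place with inversion at the methyl-bearing carbon (C5), away from the carbon that is deactivated by the adjacent acetal, and so gives the 5S,6R pair with methyl and hydroxyl syn.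

Step 4
Reactants: 7 (2R,3S)-1,1-dimethoxy-3-methyl-8-(trimethylsilyl)oct-7-yn-2-ol
Product: 8 (2R,3S)-1,1-dimethoxy-3-methyloct-7-yn-2-ol
Conditions: K2CO3 (cat.), MeOH, 23 °C
Reagents that add atoms: none
Why: Methoxide cleaves the alkynyl C–Si bond (protodesilylation) and leaves the acetal, the alcohol and both stereocentres untouched.

Step 5
Reactants: 8 (2R,3S)-1,1-dimethoxy-3-methyloct-7-yn-2-ol
Product: 9 (2R,3S)-2-hydroxy-3-methyloct-7-ynal
Conditions: 1 M aq. HCl, THF, 40 °C; NaHCO3 to pH 6; used crude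
Reagents that add atoms: water O
Why: Acid-catalysed acetal hydrolysis frees the α-hydroxy aldehyde (in equilibrium with its hydrate and dimer), which is taken on at once so that C6 is not epimerised.

**East fragment (C8–C14 and the acrylate carbons)**

Step 6
Reactants: 10 pent-4-yn-1-ol
Product: 11 tert-butyldimethyl(pent-4-yn-1-yloxy)silane
Conditions: t-BuMe2SiCl, imidazole, CH2Cl2, 0 → 23 °C
Reagents that add atoms: tert-butylchlorodimethylsilane CC(C)(C)[Si](C)(C)Cl
Why: Silyl ether formation protects the future C14 hydroxyl through the organoaluminium and oxidation steps.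

Step 7
Reactants: 11 tert-butyldimethyl(pent-4-yn-1-yloxy)silane and 12 oxirane
Product: 15 (E)-7-[(tert-butyldimethylsilyl)oxy]-4-methylhept-3-en-1-ol, via alkenylalane 13 (not isolated), via lithium alanate 14 (not isolated)
Conditions: Me3Al, Cp2ZrCl2 (25 mol %), CH2Cl2, 0 → 23 °C; then hexane–THF, n-BuLi, −78 °C; 12, −78 → 0 °C; aq. KNaC4H4O6
Reagents that add atoms: trimethylaluminium C[Al](C)C
Why: Negishi zirconium-catalysed syn-methylalumination puts the methyl group on the internal alkyne carbon (C11) and aluminium on the terminal one (C10), and the derived alanate opens oxirane with retention of the alkene geometry, which gives the E-trisubstituted alkene needed for the trans epoxide.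

Step 8
Reactants: 15 (E)-7-[(tert-butyldimethylsilyl)oxy]-4-methylhept-3-en-1-ol
Product: 16 (E)-7-[(tert-butyldimethylsilyl)oxy]-4-methylhept-3-enal
Conditions: Dess–Martin periodinane, NaHCO3, CH2Cl2, 0 °C; used at once
Reagents that add atoms: none
Why: Buffered Dess–Martin oxidation gives the β,γ-unsaturated aldehyde without moving the double bond into conjugation.

Step 9
Reactants: 16 (E)-7-[(tert-butyldimethylsilyl)oxy]-4-methylhept-3-enal and 17 methyl propiolate
Product: 19 methyl (5E)-9-[(tert-butyldimethylsilyl)oxy]-3-hydroxy-6-methyl-2-methylidenenon-5-enoate (both C3 epimers), via vinylalane 18 (not isolated)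
Conditions: 17, iBu2AlH, 4-methylmorpholine N-oxide, THF, 0 °C; then 16, −78 → 0 °C; aq. KNaC4H4O6
Reagents that add atoms: none
Why: 1,4-Hydroalumination of the propiolate gives the α-aluminoacrylate, which adds to the aldehyde (vinylalumination, a fast non-basic route to the Morita–Baylis–Hillman adduct) without isomerising the β,γ-alkene; the new carbinol centre is erased in step 10.

Step 10
Reactants: 19 methyl (5E)-9-[(tert-butyldimethylsilyl)oxy]-3-hydroxy-6-methyl-2-methylidenenon-5-enoate
Product: 20 methyl (2Z,5E)-2-(bromomethyl)-9-[(tert-butyldimethylsilyl)oxy]-6-methylnona-2,5-dienoate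
Conditions: NBS, Me2S, CH2Cl2, 0 → 23 °C
Reagents that add atoms: N-bromosuccinimide O=C1CCC(=O)N1Br
Why: Bromodimethylsulfonium activation of the allylic hydroxyl (Corey–Kim-type) and SN2' return of bromide give the thermodynamically preferred Z 2-(bromomethyl)enoate under neutral conditions that spare the silyl ether and the trisubstituted alkene.

**Union and endgame**

Step 11
Reactants: 9 (2R,3S)-2-hydroxy-3-methyloct-7-ynal and 20 methyl (2Z,5E)-2-(bromomethyl)-9-[(tert-butyldimethylsilyl)oxy]-6-methylnona-2,5-dienoate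
Product: 22 (4S,5R)-4-[(2E)-6-hydroxy-3-methylhex-2-en-1-yl]-5-[(1R,2S)-1-hydroxy-2-methylhept-6-yn-1-yl]-3-methylideneoxolan-2-one, via hydroxy ester 21 (not isolated)
Conditions: In, THF–H2O (1:1), 23 °C; then 1 M aq. HCl, 23 °C
Reagents that add atoms: none
Why: In this Barbier-type indium-mediated 2-(alkoxycarbonyl)allylation in water the free C6 hydroxyl and the aldehyde oxygen chelate the metal, so C7 forms syn to C6-OH (7R), the chair transition state with the C9 chain cis to the metal-bearing CH2 gives the 7,8-syn adduct (8S), and acid then closes the cis γ-lactone on O7 and removes the silyl group.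

Step 12
Reactants: 22 (4S,5R)-4-[(2E)-6-hydroxy-3-methylhex-2-en-1-yl]-5-[(1R,2S)-1-hydroxy-2-methylhept-6-yn-1-yl]-3-methylideneoxolan-2-one
Product: 23 (4S,5R)-5-[(1R,2S)-1-hydroxy-2-methylhept-6-yn-1-yl]-4-{[(2R,3R)-3-(3-hydroxypropyl)-3-methyloxiran-2-yl]methyl}-3-methylideneoxolan-2-one
Conditions: 1,2:4,5-di-O-isopropylidene-β-D-erythro-2,3-hexodiulo-2,6-pyranose (Shi ketone, 1 equiv), KHSO5 (as the triple salt), NaHCO3, Bu4NHSO4 (cat.), MeCN–H2O, 0 °C, pH 8
Reagents that add atoms: potassium peroxymonosulfate [K+].[O-]S(=O)(=O)OO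
Why: In this Shi epoxidation the electrophilic chiral dioxirane attacks only the electron-rich E-trisubstituted alkene (the methylidene lactone and the alkyne are inert), the D-fructose-derived ketone gives the 10R,11R epoxide, and the pH 8 protocol spares the lactone.

Step 13
Reactants: 23 (4S,5R)-5-[(1R,2S)-1-hydroxy-2-methylhept-6-yn-1-yl]-4-{[(2R,3R)-3-(3-hydroxypropyl)-3-methyloxiran-2-yl]methyl}-3-methylideneoxolan-2-one
Product: 24 3-[(2R,3R)-3-{[(2R,3S)-2-[(1R,2S)-1-hydroxy-2-methylhept-6-yn-1-yl]-4-methylidene-5-oxooxolan-3-yl]methyl}-2-methyloxiran-2-yl]propanal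
Conditions: 2,2,6,6-tetramethylpiperidin-1-oxyl (TEMPO, 20 mol %), PhI(OAc)2, NaHCO3, CH2Cl2, 0 → 23 °C
Reagents that add atoms: none
Why: The oxoammonium (TEMPO) oxidation takes the primary alcohol and leaves the hindered secondary C6 hydroxyl, and the bicarbonate buffer keeps the γ,δ-epoxy alcohol from closing to a tetrahydrofuran.

Step 14
Reactants: 24 3-[(2R,3R)-3-{[(2R,3S)-2-[(1R,2S)-1-hydroxy-2-methylhept-6-yn-1-yl]-4-methylidene-5-oxooxolan-3-yl]methyl}-2-methyloxiran-2-yl]propanal
Product: 25 target CNP0124069.2, the (5S,6R,7R,8S,10R,11R,14S) 14-membered carbocycle with 1-methylidene, 5-methyl, 6-hydroxy, cis-fused α-methylidene γ-lactone on C7(O)/C8, 10,11-epoxide with 11-methyl, and 14-hydroxy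
Conditions: CrCl2 (20 mol %), (R)-N-[2-(4-isopropyl-4,5-dihydrooxazol-2-yl)-6-methylphenyl]methanesulfonamide (22 mol %), 1,8-bis(dimethylamino)naphthalene (22 mol %), NiCl2(PPh3)2 (5 mol %), Mn (3 equiv), Cp2ZrCl2 (1.2 equiv), LiCl (2 equiv), 2,4,6-collidine·HCl (1.2 equiv), MeCN, 23 °C, slow addition of 24 to 2 mM; aq. NaHCO3 work-up
Reagents that add atoms: none
Why: Proposed new method: a nickel/chromium-catalysed, ligand-controlled, branched (Markovnikov) reductive alkyne–aldehyde macrocyclisation in which zerovalent nickel–phosphine (formed from NiCl2(PPh3)2 by divalent chromium and Mn) is protonated by collidinium chloride to a nickel hydride species that adds across the terminal alkyne with nickel on the internal carbon C1, the 1,1-disubstituted alkenyl group passes to trivalent chromium bound to the chiral sulfonamide–oxazoline ligand and adds to the C14 aldehyde on the ligand-defined face to close the 14-membered ring with the 14S carbinol and the exocyclic methylidene (the ligand antipode is used if a pilot run shows 14R), Cp2ZrCl2 frees chromium from the alkoxide and Mn returns it to the divalent state; the closest known reaction types are the coupling of terminal alkynes with aldehydes to 2-substituted allylic alcohols with stoichiometric CrCl2 and catalytic NiCl2, PPh3 and water, and the catalytic asymmetric Nozaki–Hiyama–Kishi macrocyclisation of 2-iodoalkenes, neither of which has been run as a chromium-catalytic, ligand-controlled ring closure of an alkynal.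

## Compound list

1 | 5-chloropent-1-yne | C#CCCCCl | starting material
2 | (5-chloropent-1-yn-1-yl)lithium | [Li]C#CCCCCl | intermediate
3 | (5-chloropent-1-yn-1-yl)trimethylsilane | C[Si](C)(C)C#CCCCCl | intermediate
4 | (E)-1,1-dimethoxybut-2-ene | C/C=C/C(OC)OC | starting material
5 | (2R,3S)-2-(dimethoxymethyl)-3-methyloxirane | C[C@@H]1O[C@H]1C(OC)OC | intermediate
6 | [5-(trimethylsilyl)pent-4-yn-1-yl]magnesium chloride | C[Si](C)(C)C#CCCC[Mg]Cl | intermediate
7 | (2R,3S)-1,1-dimethoxy-3-methyl-8-(trimethylsilyl)oct-7-yn-2-ol | C[Si](C)(C)C#CCCC[C@H](C)[C@@H](O)C(OC)OC | intermediate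
8 | (2R,3S)-1,1-dimethoxy-3-methyloct-7-yn-2-ol | C#CCCC[C@H](C)[C@@H](O)C(OC)OC | intermediate
9 | (2R,3S)-2-hydroxy-3-methyloct-7-ynal | C#CCCC[C@H](C)[C@@H](O)C=O | intermediate
10 | pent-4-yn-1-ol | C#CCCCO | starting material
11 | tert-butyldimethyl(pent-4-yn-1-yloxy)silane | C#CCCCO[Si](C)(C)C(C)(C)C | intermediate
12 | oxirane | C1CO1 | starting material
13 | {(1E)-5-[(tert-butyldimethylsilyl)oxy]-2-methylpent-1-en-1-yl}dimethylalane | C[Al](C)/C=C(\C)CCCO[Si](C)(C)C(C)(C)C | intermediate
14 | lithium butyl{(1E)-5-[(tert-butyldimethylsilyl)oxy]-2-methylpent-1-en-1-yl}dimethylaluminate | [Li+].CCCC[Al-](C)(C)/C=C(\C)CCCO[Si](C)(C)C(C)(C)C | intermediate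
15 | (E)-7-[(tert-butyldimethylsilyl)oxy]-4-methylhept-3-en-1-ol | OCC/C=C(\C)CCCO[Si](C)(C)C(C)(C)C | intermediate
16 | (E)-7-[(tert-butyldimethylsilyl)oxy]-4-methylhept-3-enal | O=CC/C=C(\C)CCCO[Si](C)(C)C(C)(C)C | intermediate
17 | methyl propiolate | C#CC(=O)OC | starting material
18 | [1-(methoxycarbonyl)ethenyl]bis(2-methylpropyl)alane | C=C(C(=O)OC)[Al](CC(C)C)CC(C)C | intermediate
19 | methyl (5E)-9-[(tert-butyldimethylsilyl)oxy]-3-hydroxy-6-methyl-2-methylidenenon-5-enoate (both C3 epimers) | COC(=O)C(=C)C(O)C/C=C(\C)CCCO[Si](C)(C)C(C)(C)C | intermediate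
20 | methyl (2Z,5E)-2-(bromomethyl)-9-[(tert-butyldimethylsilyl)oxy]-6-methylnona-2,5-dienoate | COC(=O)/C(CBr)=C/C/C=C(\C)CCCO[Si](C)(C)C(C)(C)C | intermediate
21 | methyl (3S,4R,5R,6S)-3-{(2E)-6-[(tert-butyldimethylsilyl)oxy]-3-methylhex-2-en-1-yl}-4,5-dihydroxy-6-methyl-2-methylideneundec-10-ynoate | C#CCCC[C@H](C)[C@@H](O)[C@H](O)[C@H](C(=C)C(=O)OC)C/C=C(\C)CCCO[Si](C)(C)C(C)(C)C | intermediate
22 | (4S,5R)-4-[(2E)-6-hydroxy-3-methylhex-2-en-1-yl]-5-[(1R,2S)-1-hydroxy-2-methylhept-6-yn-1-yl]-3-methylideneoxolan-2-one | C#CCCC[C@H](C)[C@@H](O)[C@@H]1OC(=O)C(=C)[C@@H]1C/C=C(\C)CCCO | intermediate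
23 | (4S,5R)-5-[(1R,2S)-1-hydroxy-2-methylhept-6-yn-1-yl]-4-{[(2R,3R)-3-(3-hydroxypropyl)-3-methyloxiran-2-yl]methyl}-3-methylideneoxolan-2-one | C#CCCC[C@H](C)[C@@H](O)[C@@H]1OC(=O)C(=C)[C@@H]1C[C@H]2O[C@]2(C)CCCO | intermediate
24 | 3-[(2R,3R)-3-{[(2R,3S)-2-[(1R,2S)-1-hydroxy-2-methylhept-6-yn-1-yl]-4-methylidene-5-oxooxolan-3-yl]methyl}-2-methyloxiran-2-yl]propanal | C#CCCC[C@H](C)[C@@H](O)[C@@H]1OC(=O)C(=C)[C@@H]1C[C@H]2O[C@]2(C)CCC=O | intermediate
25 | target CNP0124069.2 (5S,6R,7R,8S,10R,11R,14S; ring locants as defined above) | C=C1CCC[C@H](C)[C@@H](O)[C@@H]2OC(=O)C(=C)[C@@H]2C[C@H]2O[C@]2(C)CC[C@@H]1O | target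

## Totals and risks

Total step count: 14.
Longest linear sequence: 9 steps (steps 6–14, from pent-4-yn-1-ol to the target).

The three steps most likely to fail:

**Step 11 (indium union).** Three stereochemical elements are fixed at once (C7, C8 and the cis lactone) and the free α-hydroxy aldehyde is fragile. The fallback replaces chelation control by catalyst control. It sets out from 8, which is silylated (t-BuMe2SiOTf, 2,6-lutidine) to the silyl ether acetal F1. Aqueous trifluoroacetic acid in CHCl3 at 0 °C unmasks the α-silyloxy aldehyde F2. A chromium-catalysed enantioselective 2-(alkoxycarbonyl)allylation with 20 (CrCl2 and a chiral 1,8-bis(oxazolin-2-yl)carbazole ligand, Mn, Me3SiCl, then acid to lactonise) gives the bis-silyl lactone F3. Here the ligand fixes C7 (against the Felkin preference of the substrate, so some loss of selectivity is expected) and the chair transition state still gives the cis lactone. Aqueous HCl in THF removes both silyl groups and the route is rejoined at 22.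

**Step 12 (late Shi epoxidation).** The lactone may open in the aqueous base and the epoxy alcohol is acid-sensitive. The fallback moves the epoxidation into the east fragment. It sets out from 19, whose only electron-rich alkene is epoxidised with the D-fructose-derived Shi ketone, KHSO5 and K2CO3 to the epoxy alcohol F4. NBS and Me2S give the epoxy bromide F5. Indium-mediated coupling with 9 in THF–pH 7 phosphate buffer, then lactonisation with catalytic 2-hydroxypyridine in toluene at 60 °C, gives the silyl ether F6. Bu4NF buffered with AcOH removes the silyl group and the route is rejoined at 23.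

**Step 14 (proposed macrocyclisation).** The nickel hydride may reduce the methylidene lactone, the alkenylchromium species may be protonated, or the ring closure may be slow. The fallback uses only known chemistry and sets out from 23. Markovnikov hydrosilylation of the alkyne with Et3SiH and [Cp*Ru(MeCN)3]PF6 in CH2Cl2 gives the vinylsilane F7. Iododesilylation with NIS in MeCN gives the 2-iodoalkene F8. TEMPO and PhI(OAc)2 with NaHCO3 give the iodo aldehyde F9. A catalytic asymmetric Nozaki–Hiyama–Kishi macrocyclisation (CrCl2 with the same sulfonamide ligand, NiCl2(2,9-dimethyl-1,10-phenanthroline), Mn, Cp2ZrCl2, LiCl, MeCN, high dilution) then forms the C1–C14 bond and the route is rejoined at 25.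

Further compounds

F1 | step 11 | tert-butyl{[(2R,3S)-1,1-dimethoxy-3-methyloct-7-yn-2-yl]oxy}dimethylsilane | C#CCCC[C@H](C)[C@@H](O[Si](C)(C)C(C)(C)C)C(OC)OC
F2 | step 11 | (2R,3S)-2-[(tert-butyldimethylsilyl)oxy]-3-methyloct-7-ynal | C#CCCC[C@H](C)[C@@H](O[Si](C)(C)C(C)(C)C)C=O
F3 | step 11 | (4S,5R)-4-{(2E)-6-[(tert-butyldimethylsilyl)oxy]-3-methylhex-2-en-1-yl}-5-{(1R,2S)-1-[(tert-butyldimethylsilyl)oxy]-2-methylhept-6-yn-1-yl}-3-methylideneoxolan-2-one | C#CCCC[C@H](C)[C@@H](O[Si](C)(C)C(C)(C)C)[C@@H]1OC(=O)C(=C)[C@@H]1C/C=C(\C)CCCO[Si](C)(C)C(C)(C)C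
F4 | step 12 | methyl 4-[(2R,3R)-3-{3-[(tert-butyldimethylsilyl)oxy]propyl}-3-methyloxiran-2-yl]-3-hydroxy-2-methylidenebutanoate (both C3 epimers) | COC(=O)C(=C)C(O)C[C@H]1O[C@]1(C)CCCO[Si](C)(C)C(C)(C)C
F5 | step 12 | methyl (2Z)-2-(bromomethyl)-4-[(2R,3R)-3-{3-[(tert-butyldimethylsilyl)oxy]propyl}-3-methyloxiran-2-yl]but-2-enoate | COC(=O)/C(CBr)=C/C[C@H]1O[C@]1(C)CCCO[Si](C)(C)C(C)(C)C
F6 | step 12 | (4S,5R)-4-{[(2R,3R)-3-{3-[(tert-butyldimethylsilyl)oxy]propyl}-3-methyloxiran-2-yl]methyl}-5-[(1R,2S)-1-hydroxy-2-methylhept-6-yn-1-yl]-3-methylideneoxolan-2-one | C#CCCC[C@H](C)[C@@H](O)[C@@H]1OC(=O)C(=C)[C@@H]1C[C@H]2O[C@]2(C)CCCO[Si](C)(C)C(C)(C)C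
F7 | step 14 | (4S,5R)-5-[(1R,2S)-1-hydroxy-2-methyl-6-(triethylsilyl)hept-6-en-1-yl]-4-{[(2R,3R)-3-(3-hydroxypropyl)-3-methyloxiran-2-yl]methyl}-3-methylideneoxolan-2-one | C=C([Si](CC)(CC)CC)CCC[C@H](C)[C@@H](O)[C@@H]1OC(=O)C(=C)[C@@H]1C[C@H]2O[C@]2(C)CCCO
F8 | step 14 | (4S,5R)-5-[(1R,2S)-1-hydroxy-6-iodo-2-methylhept-6-en-1-yl]-4-{[(2R,3R)-3-(3-hydroxypropyl)-3-methyloxiran-2-yl]methyl}-3-methylideneoxolan-2-one | C=C(I)CCC[C@H](C)[C@@H](O)[C@@H]1OC(=O)C(=C)[C@@H]1C[C@H]2O[C@]2(C)CCCO
F9 | step 14 | 3-[(2R,3R)-3-{[(2R,3S)-2-[(1R,2S)-1-hydroxy-6-iodo-2-methylhept-6-en-1-yl]-4-methylidene-5-oxooxolan-3-yl]methyl}-2-methyloxiran-2-yl]propanal | C=C(I)CCC[C@H](C)[C@@H](O)[C@@H]1OC(=O)C(=C)[C@@H]1C[C@H]2O[C@]2(C)CCC=O
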